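**Retrosynthetic overview**
- The target is the hydrolysed form of a cis-fused bicyclic methyl ketal; mild acid unveils the enone carbonyl and the benzylic alcohol at the very end.
- Key disconnection: the C6–Cα bond. A tertiary ring radical closes 5-exo onto the vinyl group of a tethered (S)-1-arylallyl alcohol (Ueno–Stork), building the quaternary carbon and the adjacent CH(CH3) centre in one step.
- The radical precursor, a mixed bromoketal, comes from NBS-mediated union of a cross-conjugated methyl dienol ether with the allylic alcohol.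
- The dienol ether comes from cyclohexa-1,3-diene (singlet oxygen / Kornblum–DeLaMare, O-methylation, α'-allylation, enolate O-methylation); the alcohol comes from p-cresol via 3,4,5-trimethoxybenzaldehyde and asymmetric vinylation.
- Ring order: the carbocycle and the arene are present from the start; the only ring made is the temporary tetrahydrofuran of the radical step, opened again in the same operation.

Assumption: ring atoms keep the numbering of the target throughout (C1 = carbonyl carbon, C2=C3 alkene, C4 = CH–OMe, C5 = CH2, C6 = quaternary carbon; Cα = CH(CH3), Cβ = CH(OH)Ar).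

**Route**

Step 1
Reactants: 1 p-cresol
Product: 4 3,5-dibromo-4-hydroxybenzaldehyde, via 2,6-dibromo-4-methylphenol 2 (not isolated), via 2,6-dibromo-4-(dibromomethyl)phenol 3 (not isolated)
Conditions: Br2 (2.0 equiv), o-dichlorobenzene, 35 °C; Br2 (2.1 equiv), 155 °C; H2O, 100 °C
Reagents that add atoms: bromine BrBr; water O
Why: Electrophilic aromatic bromination fills both positions ortho to the phenol, hot side-chain bromination then gives the benzal bromide, and its hydrolysis delivers the aldehyde (the technical cresol-to-hydroxybenzaldehyde sequence); no stereocentre.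

Step 2
Reactants: 4 3,5-dibromo-4-hydroxybenzaldehyde
Product: 6 3,4,5-trimethoxybenzaldehyde, via sodium 4-formyl-2,6-dimethoxyphenolate 5 (not isolated)
Conditions: NaOMe (4 equiv), CuCl (5 mol %), DMF/MeOH, 115 °C; then Me2SO4 (excess), 60 °C
Reagents that add atoms: sodium methoxide [Na+].[O-]C; dimethyl sulfate COS(=O)(=O)OC
Why: CuCl-catalysed Ullmann-type methoxylation replaces both aryl bromides of the phenolate, and the sodium phenolate is then O-methylated in the same pot (Williamson etherification); no stereocentre.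

Step 3
Reactants: 6 3,4,5-trimethoxybenzaldehyde; 7 vinylmagnesium bromide
Product: 9 (S)-1-(3,4,5-trimethoxyphenyl)prop-2-en-1-ol, via divinylzinc 8 (not isolated)
Conditions: 7 (2.6 equiv), ZnCl2 (1.3 equiv), THF/Et2O, 0 °C, then 1,4-dioxane, filter; 6, (−)-3-exo-morpholinoisoborneol [(−)-MIB, 5 mol %], toluene, −10 °C; aqueous work-up
Reagents that add atoms: none
Why: Amino-alcohol-catalysed enantioselective 1,2-addition of a vinylzinc reagent delivers vinyl to the Si face of the aldehyde, as in the Et2Zn/ArCHO benchmark with (−)-MIB, which sets the (S) carbinol centre that becomes Cβ of the target.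

Step 4
Reactants: 10 cyclohexa-1,3-diene
Product: 12 (R)-4-hydroxycyclohex-2-en-1-one, via meso-2,3-dioxabicyclo[2.2.2]oct-5-ene 11 (not isolated)
Conditions: O2, tetraphenylporphyrin (0.1 mol %), white LED, CH2Cl2, −20 °C; then 9-O-acetylated 6'-hydroxy cinchona base (5 mol %), rt
Reagents that add atoms: dioxygen O=O
Why: [4+2] cycloaddition of singlet oxygen gives the meso endoperoxide, and the chiral base then removes one of the two enantiotopic bridgehead protons (Kornblum–DeLaMare rearrangement, a desymmetrisation), which sets C4; the catalyst pseudoenantiomer (cupreine or cupreidine series) that gives (R) is used.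

Step 5
Reactants: 12 (R)-4-hydroxycyclohex-2-en-1-one
Product: 13 (R)-4-methoxycyclohex-2-en-1-one
Conditions: MeI (5 equiv), Ag2O (1.5 equiv), 4 Å molecular sieves, CH2Cl2, rt, dark
Reagents that add atoms: iodomethane CI
Why: Purdie methylation etherifies the secondary alcohol without strong base, so the γ-hydroxy enone neither isomerises nor racemises and C4 stays (R).

Step 6
Reactants: 13 (R)-4-methoxycyclohex-2-en-1-one; 14 allyl bromide
Product: 16 (4R)-6-allyl-4-methoxycyclohex-2-en-1-one (C6 epimer mixture), via lithium (4R)-4-methoxycyclohexa-1,5-dien-1-olate 15 (not isolated)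
Conditions: LiN(iPr)2 (1.05 equiv), THF, −78 °C; 14 (1.2 equiv), DMPU, −78 → −20 °C
Reagents that add atoms: none
Why: Kinetic α'-deprotonation gives the cross-conjugated dienolate, which is C-allylated (enolate alkylation); the C6 epimer ratio is of no consequence because C6 becomes planar in steps 7 and 9.

Step 7
Reactants: 16 (4R)-6-allyl-4-methoxycyclohex-2-en-1-one
Product: 18 (5R)-1-allyl-2,5-dimethoxycyclohexa-1,3-diene, via potassium (4R)-2-allyl-4-methoxycyclohexa-1,5-dien-1-olate 17 (not isolated)
Conditions: KN(SiMe3)2 (1.15 equiv), THF, −78 °C (ketone added to base); DMPU, MeOTf (1.3 equiv), −78 °C; Et3N quench, basic alumina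
Reagents that add atoms: methyl trifluoromethanesulfonate COS(=O)(=O)C(F)(F)F
Why: Kinetic α'-deprotonation gives the fully substituted potassium dienolate, and the hard electrophile MeOTf with DMPU alkylates it on oxygen (enolate O-alkylation, favoured because C-alkylation would have to build a quaternary centre); C4 is untouched.

Step 8
Reactants: 18 (5R)-1-allyl-2,5-dimethoxycyclohexa-1,3-diene; 9 (S)-1-(3,4,5-trimethoxyphenyl)prop-2-en-1-ol
Product: 19 (1R,4R,6R)-6-allyl-6-bromo-1,4-dimethoxy-1-{[(1S)-1-(3,4,5-trimethoxyphenyl)prop-2-en-1-yl]oxy}cyclohex-2-ene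
Conditions: NBS (1.05 equiv), 9 (1.3 equiv), 2,6-lutidine (0.5 equiv), CH2Cl2, −78 → −40 °C; crude product used at once
Reagents that add atoms: N-bromosuccinimide O=C1CCC(=O)N1Br
Why: Ueno–Stork bromoketalisation: Br+ adds to the enol-ether carbon C6 anti to the C4 methoxy group (the same sense as α'-alkylation of 4-alkoxycyclohexenone enolates), and alcohol 9 opens the bromo-oxocarbenium ion at C1 anti to bromine, so the tether oxygen ends cis to the C4 methoxy group (C1 R).

Step 9
Reactants: 19 mixed bromoketal
Product: 21 megaphone (4R,6R)-6-[(1S,2S)-1-hydroxy-1-(3,4,5-trimethoxyphenyl)propan-2-yl]-4-methoxy-6-(prop-2-en-1-yl)cyclohex-2-en-1-one, via cis-fused hexahydrobenzofuran ketal 20 (not isolated)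
Conditions: Bu3SnH (1.5 equiv), Et3B (0.2 equiv), air, toluene (0.03 M), 0 °C → rt; then 1 M aq HCl, THF, 0 °C
Reagents that add atoms: water O
Why: Ueno–Stork 5-exo-trig radical cyclisation: the tertiary C6 radical adds to the internal vinyl carbon through a chair-like Beckwith–Houk transition state with aryl pseudoequatorial, which forges the quaternary C6–Cα bond cis to the tether oxygen (C6 R) and places the new methyl trans to aryl (Cα S); Bu3SnH reduces the primary radical and mild acid hydrolyses the mixed ketal to the enone and the free benzylic alcohol.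

Two points on step 9:
- In the desired isomer the allyl group is trans to the CH2 radical, so a second 5-exo closure onto the allyl group would need a trans-fused diquinane and is not expected to compete.
- Both fragments are enantioenriched, so the minor enantiomer of either one ends up in a diastereomer that is removed by chromatography.

**Compound list**

1 | p-cresol | Cc1ccc(O)cc1 | starting material
2 | 2,6-dibromo-4-methylphenol | Cc1cc(Br)c(O)c(Br)c1 | intermediate
3 | 2,6-dibromo-4-(dibromomethyl)phenol | BrC(Br)c1cc(Br)c(O)c(Br)c1 | intermediate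
4 | 3,5-dibromo-4-hydroxybenzaldehyde | O=Cc1cc(Br)c(O)c(Br)c1 | intermediate
5 | sodium 4-formyl-2,6-dimethoxyphenolate | [Na+].[O-]c1c(OC)cc(C=O)cc1OC | intermediate
6 | 3,4,5-trimethoxybenzaldehyde | COc1cc(C=O)cc(OC)c1OC | intermediate
7 | vinylmagnesium bromide | C=C[Mg]Br | starting material
8 | divinylzinc | C=C[Zn]C=C | intermediate
9 | (S)-1-(3,4,5-trimethoxyphenyl)prop-2-en-1-ol | O[C@@H](C=C)c1cc(OC)c(OC)c(OC)c1 | intermediate
10 | cyclohexa-1,3-diene | C1=CC=CCC1 | starting material
11 | meso-2,3-dioxabicyclo[2.2.2]oct-5-ene | C1C[C@@H]2C=C[C@H]1OO2 | intermediate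
12 | (R)-4-hydroxycyclohex-2-en-1-one | O=C1C=C[C@H](O)CC1 | intermediate
13 | (R)-4-methoxycyclohex-2-en-1-one | O=C1C=C[C@H](OC)CC1 | intermediate
14 | allyl bromide | C=CCBr | starting material
15 | lithium (4R)-4-methoxycyclohexa-1,5-dien-1-olate | [Li+].[O-]C1=CC[C@@H](OC)C=C1 | intermediate
16 | (4R)-6-allyl-4-methoxycyclohex-2-en-1-one, C6 epimer mixture | C=CCC1C[C@@H](OC)C=CC1=O | intermediate
17 | potassium (4R)-2-allyl-4-methoxycyclohexa-1,5-dien-1-olate | [K+].[O-]C1=C(CC=C)C[C@@H](OC)C=C1 | intermediate
18 | (5R)-1-allyl-2,5-dimethoxycyclohexa-1,3-diene | C=CCC1=C(OC)C=C[C@H](OC)C1 | intermediate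
19 | (1R,4R,6R)-6-allyl-6-bromo-1,4-dimethoxy-1-{[(1S)-1-(3,4,5-trimethoxyphenyl)prop-2-en-1-yl]oxy}cyclohex-2-ene (target numbering) | C=CC[C@@]1(Br)C[C@@H](OC)C=C[C@@]1(OC)O[C@@H](C=C)c2cc(OC)c(OC)c(OC)c2 | intermediate
20 | (2S,3S,3aR,5R,7aR)-3a-allyl-5,7a-dimethoxy-3-methyl-2-(3,4,5-trimethoxyphenyl)-2,3,3a,4,5,7a-hexahydrobenzofuran | C=CC[C@]1([C@H](C)[C@H](O2)c3cc(OC)c(OC)c(OC)c3)C[C@@H](OC)C=C[C@]12OC | intermediate
21 | megaphone, (4R,6R)-6-[(1S,2S)-1-hydroxy-1-(3,4,5-trimethoxyphenyl)propan-2-yl]-4-methoxy-6-(prop-2-en-1-yl)cyclohex-2-en-1-one | C=CC[C@]1([C@H](C)[C@H](O)c2cc(OC)c(OC)c(OC)c2)C[C@@H](OC)C=CC1=O | target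

**Step count**

Total: 9 steps. Longest linear sequence: 6 steps (10 → 12 → 13 → 16 → 18 → 19 → 21, steps 4 to 9).

**Three steps most likely to fail, with fallbacks**

Step 7 (enolate O-methylation). C-methylation or γ-deprotonation at C4 could compete, and 18 is acid-labile. The fallback sets out from 16 and comes back at 18, making the enol ether by ketal elimination instead of enolate O-alkylation. Aprotic Noyori ketalisation of 16 (Me3SiOMe, Me3SiOTf 5 mol %, CH2Cl2, −78 °C) gives the dimethyl ketal (4R)-6-allyl-1,1,4-trimethoxycyclohex-2-ene F1 without acid-promoted loss of methanol. Gassman-type elimination (Me3SiOTf, iPr2NEt, CH2Cl2, −20 °C) then removes one methanol towards C6 to give 18. Deprotonation at C4 instead of C6 is the risk here.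

Step 8 (bromoketalisation). The oxocarbenium ion next to a fully substituted carbon may be too crowded for the hindered, acid-sensitive alcohol 9. The fallback sets out from 18 and 9 and comes back at 19, splitting the union into two easier events. NBS in MeOH/CH2Cl2 with 2,6-lutidine at −78 °C gives the bromo dimethyl ketal (4R,6R)-6-allyl-6-bromo-1,1,4-trimethoxycyclohex-2-ene F2 (small nucleophile, same anti addition). Alcohol 9 is silylated (Me3SiCl, imidazole, CH2Cl2) to (S)-trimethyl{[1-(3,4,5-trimethoxyphenyl)prop-2-en-1-yl]oxy}silane F3. Noyori-type transketalisation of F2 with F3 (Me3SiOTf 5 mol %, CH2Cl2, −78 °C) exchanges one methoxy group for the chiral alkoxy group anti to bromine and gives 19.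

Step 9 (tertiary-radical cyclisation). The tertiary bromide may eliminate, the radical may be reduced before it cyclises, or the Cα selectivity may be low. The fallback sets out from 13 (with 9 and 14) and comes back at 21; it forms the C6–Cα bond with a secondary radical and installs the allyl group last.
- 13 is O-methylated (KN(SiMe3)2, DMPU, MeOTf, −78 °C) to (5R)-2,5-dimethoxycyclohexa-1,3-diene F4.
- NBS and 9 give the secondary bromoketal (4R)-6-bromo-1,4-dimethoxy-1-{[(1S)-1-(3,4,5-trimethoxyphenyl)prop-2-en-1-yl]oxy}cyclohex-2-ene F5 as a C1/C6 mixture.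
- Bu3SnH/Et3B cyclisation gives the cis-fused ketal (2S,3S,5R)-5,7a-dimethoxy-3-methyl-2-(3,4,5-trimethoxyphenyl)-2,3,3a,4,5,7a-hexahydrobenzofuran F6, which is hydrolysed without isolation (PPTS, aqueous acetone) to the hydroxy enone (4R)-6-[(1S,2S)-1-hydroxy-1-(3,4,5-trimethoxyphenyl)propan-2-yl]-4-methoxycyclohex-2-en-1-one F7.
- Double deprotonation (KN(SiMe3)2, 2.2 equiv, THF, −78 °C) and 14 then allylate C6 trans to the C4 methoxy group to give 21.

In this order the configuration of the ketal carbon no longer matters; the quaternary centre is set by ring-controlled enolate alkylation.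

**Further compounds**

F1 | step 7 | (4R)-6-allyl-1,1,4-trimethoxycyclohex-2-ene (target numbering, C6 epimer mixture) | C=CCC1C[C@@H](OC)C=CC1(OC)OC
F2 | step 8 | (4R,6R)-6-allyl-6-bromo-1,1,4-trimethoxycyclohex-2-ene (target numbering) | C=CC[C@@]1(Br)C[C@@H](OC)C=CC1(OC)OC
F3 | step 8 | (S)-trimethyl{[1-(3,4,5-trimethoxyphenyl)prop-2-en-1-yl]oxy}silane | C[Si](C)(C)O[C@@H](C=C)c1cc(OC)c(OC)c(OC)c1
F4 | step 9 | (5R)-2,5-dimethoxycyclohexa-1,3-diene | COC1=CC[C@@H](OC)C=C1
F5 | step 9 | (4R)-6-bromo-1,4-dimethoxy-1-{[(1S)-1-(3,4,5-trimethoxyphenyl)prop-2-en-1-yl]oxy}cyclohex-2-ene (C1/C6 mixture) | BrC1C[C@@H](OC)C=CC1(OC)O[C@@H](C=C)c1cc(OC)c(OC)c(OC)c1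
F6 | step 9 | (2S,3S,5R)-5,7a-dimethoxy-3-methyl-2-(3,4,5-trimethoxyphenyl)-2,3,3a,4,5,7a-hexahydrobenzofuran (cis-fused, 3a/7a mixture) | C1([C@H](C)[C@H](O2)c3cc(OC)c(OC)c(OC)c3)C[C@@H](OC)C=CC12OC
F7 | step 9 | (4R)-6-[(1S,2S)-1-hydroxy-1-(3,4,5-trimethoxyphenyl)propan-2-yl]-4-methoxycyclohex-2-en-1-one (C6 epimer mixture) | O=C1C=C[C@H](OC)CC1[C@H](C)[C@H](O)c1cc(OC)c(OC)c(OC)c1
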